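**Retrosynthetic overview** (flavanone numbering: O1, C2 bears ring B, C3 bears OMe, C4 is the carbonyl; ring A is the fused arene, ring C the pyranone)
1. Target 19 ⇐ protected trans-3-methoxyflavanone 17 (remove the 5-O-methyl and two O-benzyl groups) ⇐ (R)-3-methoxy-2H-chromene 13 (raise C4 to the ketone by hydroboration/oxidation, equilibrate C3).
2. Chromene 13 ⇐ salicylaldehyde 2 + (Z)-α-methoxycinnamic acid 9: one isothiourea-catalysed cascade forms O1–C2 (oxa-Michael) and C3–C4 (aldol) and sets C2; the carboxyl of 9 is a traceless activating group that leaves as CO2 through a temporary β-lactone ring.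
3. Enabling feature: ring A is a salicyl unit, with phenolic O1 on C8a ortho to C4a, which carries C4; as its aldehyde it offers a nucleophilic oxygen and an electrophilic carbon in 1,4-relation. C3 with its OMe is the α-carbon, and C2 with ring B the β-carbon, of a cinnamoyl unit.
4. Rings A and B are bought as arenes (3,4,5-trimethoxyphenol 1, methoxyhydroquinone 3); ring C is the only ring built, in step 6.
5. Acid 9 ⇐ aldehyde 6 (Horner–Wadsworth–Emmons) ⇐ 3; aldehyde 2 ⇐ 1 (ortho-formylation).

Key step: step 6

Assumption: the isothiourea is taken to be face-selective here, as it is in its known conjugate additions; one calibration run settles the choice of catalyst enantiomer for the (2R) series.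

Step 1
Reactants: 1 3,4,5-trimethoxyphenol
Product: 2 6-hydroxy-2,3,4-trimethoxybenzaldehyde
Conditions: MgCl2, Et3N, (CH2O)n, MeCN, reflux; aq. HCl work-up
Reagents that add atoms: paraformaldehyde (as formaldehyde), C=O
Why: Magnesium-phenoxide-directed ortho-formylation should formylate one of the two equivalent positions ortho to the hydroxyl group, a second equivalent of formaldehyde acting as hydride acceptor.

Step 2
Reactants: 3 2-methoxybenzene-1,4-diol
Product: 4 1,4-bis(benzyloxy)-2-methoxybenzene
Conditions: BnBr, K2CO3, DMF, rt, under N2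
Reagents that add atoms: benzyl bromide, BrCc1ccccc1
Why: Williamson etherification should mask both hydroquinone oxygens as benzyl ethers that are removable later by hydrogenolysis.

Step 3
Reactants: 4 1,4-bis(benzyloxy)-2-methoxybenzene
Product: 6 2,5-bis(benzyloxy)-4-methoxybenzaldehyde, via aryl iminium chloride 5 (not isolated)
Conditions: POCl3, DMF, 0 to 60 °C; then H2O, rt
Reagents that add atoms: N,N-dimethylformamide, CN(C)C=O; phosphoryl chloride, O=P(Cl)(Cl)Cl (chloride of 5 only); water, O
Why: Vilsmeier–Haack formylation should take place para to the methoxy group and ortho to a benzyloxy group, the position activated by both, as with 1,2,4-trialkoxybenzenes.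

Step 4
Reactants: 6 2,5-bis(benzyloxy)-4-methoxybenzaldehyde; 7 methyl 2-(dimethoxyphosphoryl)-2-methoxyacetate
Product: 8 methyl (Z)-3-[2,5-bis(benzyloxy)-4-methoxyphenyl]-2-methoxyprop-2-enoate
Conditions: NaH, THF, 0 °C to rt
Reagents that add atoms: none
Why: Horner–Wadsworth–Emmons olefination with the α-methoxy phosphonoacetate should give mainly the (Z)-alkene (aryl trans to the ester), which is separated from the minor isomer.

Step 5
Reactants: 8 methyl (Z)-3-[2,5-bis(benzyloxy)-4-methoxyphenyl]-2-methoxyprop-2-enoate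
Product: 9 (Z)-3-[2,5-bis(benzyloxy)-4-methoxyphenyl]-2-methoxyprop-2-enoic acid
Conditions: LiOH, THF/H2O, rt; then aq. HCl
Reagents that add atoms: lithium hydroxide, [Li+].[OH-]
Why: Ester saponification should give the free acid without touching the enol ether or the benzyl ethers.

Step 6
Reactants: 9 (Z)-3-[2,5-bis(benzyloxy)-4-methoxyphenyl]-2-methoxyprop-2-enoic acid; 2 6-hydroxy-2,3,4-trimethoxybenzaldehyde
Product: 13 (R)-2-[2,5-bis(benzyloxy)-4-methoxyphenyl]-3,5,6,7-tetramethoxy-2H-chromene, via mixed pivalic anhydride 10 (not isolated), via 2-formylaryl ester 11 (not isolated), via chromane β-lactone 12 (not isolated)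
Conditions: Piv2O, i-Pr2NEt, CH2Cl2, 0 °C; then 2 and the isothiourea cis-3-isopropyl-2-phenyl-3,4-dihydro-2H-benzo[4,5]thiazolo[3,2-a]pyrimidine (HyperBTM, 10 mol%, used as whichever enantiomer delivers the (R)-chromene), 0 to 40 °C
Reagents that add atoms: pivalic anhydride, CC(C)(C)C(=O)OC(=O)C(C)(C)C (pivaloyl group of 10 only)
Why: Proposed new method: the isothiourea is acylated by anhydride 10 (and, after O-acylation of 2, by the active aryl ester 11) to an α,β-unsaturated acylammonium ion held s-cis by the sulfur–carbonyl oxygen contact; the aryloxide of 2 adds to its β-carbon (O1–C2), the ammonium enolate closes the pyran ring by aldol addition of C3 to the formyl carbon C4 (6-exo-trig at the carbonyl), and the alkoxide lactonises onto the acylammonium carbon (4-exo-trig) to release the catalyst and β-lactone 12, which loses CO2 by retro-[2+2] cleavage to give 13. The closest known reaction type is the isothiourea-catalysed, acyl-transfer-initiated thia-Michael/aldol/β-lactonisation/decarboxylation cascade of S-(2-formylaryl) α,β-unsaturated thioesters to 2-substituted 2H-thiochromenes, together with Michael/aldol/lactonisation cascades of unsaturated acylammonium ions with carbon nucleophiles; an aryloxide donor and an α-alkoxy acceptor have not been shown. The only stereocentre that survives, C2, is set in the oxa-Michael step by the catalyst, whose phenyl group shields one face of the planar acylammonium ion; the C3 and C4 centres of 12 are erased on decarboxylation. The step needs 1,4- over 1,2-addition of the aryloxide, which is secured because O-acylation only leads to ester 11, which the catalyst re-ionises to the same ion pair, while aldol closure and loss of CO2 are irreversible and drain the reversible oxa-Michael equilibrium. It also needs the catalyst to attack the cinnamoyl and not the pivaloyl carbonyl of 10, which the tert-butyl group should ensure, and no racemic background, which is why no achiral nucleophilic amine is present.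

Step 7
Reactants: 13 (R)-2-[2,5-bis(benzyloxy)-4-methoxyphenyl]-3,5,6,7-tetramethoxy-2H-chromene
Product: 15 (2R,3R,4S)-2-[2,5-bis(benzyloxy)-4-methoxyphenyl]-3,5,6,7-tetramethoxychroman-4-ol, via C4 alkylborane 14 (not isolated)
Conditions: BH3·THF, THF, 0 °C; then H2O2, aq. NaOH, 0 °C
Reagents that add atoms: borane (as BH3·THF), B (boron of 14 only); hydrogen peroxide, OO
Why: Hydroboration–oxidation of the enol ether should place boron at C4 (β to the methoxy oxygen, benzylic, less substituted) and hydrogen at C3, syn and on the face anti to the C2 aryl group, and oxidation with retention gives the 4-ol; the C3 centre formed here (OMe cis to aryl) is corrected in step 8.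

Step 8
Reactants: 15 (2R,3R,4S)-2-[2,5-bis(benzyloxy)-4-methoxyphenyl]-3,5,6,7-tetramethoxychroman-4-ol
Product: 17 (2R,3R)-2-[2,5-bis(benzyloxy)-4-methoxyphenyl]-3,5,6,7-tetramethoxychroman-4-one, via cis ketone 16 (not isolated)
Conditions: Dess–Martin periodinane, pyridine, CH2Cl2, 0 °C to rt; then Et3N (20 mol%), CH2Cl2, rt
Reagents that add atoms: none
Why: Dess–Martin oxidation of the benzylic alcohol gives the 2,3-cis ketone 16, whose C3 centre, α to the carbonyl, should equilibrate through the enol under mild amine base to the more stable 2,3-trans (diequatorial) ketone while C2 is not touched.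

Step 9
Reactants: 17 (2R,3R)-2-[2,5-bis(benzyloxy)-4-methoxyphenyl]-3,5,6,7-tetramethoxychroman-4-one
Product: 18 (2R,3R)-2-[2,5-bis(benzyloxy)-4-methoxyphenyl]-5-hydroxy-3,6,7-trimethoxychroman-4-one
Conditions: BCl3, CH2Cl2, −78 to −20 °C; then H2O
Reagents that add atoms: none
Why: Chelation-controlled ether cleavage by BCl3 should remove only the methyl group peri to the C4 carbonyl (six-membered boron chelate), the other methyl ethers and, at low temperature, the benzyl ethers lacking this activation.

Step 10
Reactants: 18 (2R,3R)-2-[2,5-bis(benzyloxy)-4-methoxyphenyl]-5-hydroxy-3,6,7-trimethoxychroman-4-one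
Product: 19 (2R,3R)-2-(2,5-dihydroxy-4-methoxyphenyl)-5-hydroxy-3,6,7-trimethoxychroman-4-one
Conditions: H2 (1 atm), Pd/C, EtOAc, rt
Reagents that add atoms: none
Why: Catalytic hydrogenolysis of the two benzyl ethers under neutral conditions should unveil the hydroquinone without epimerising C2 or C3 or reducing the chelated ketone.

**Compound list**
1 | 3,4,5-trimethoxyphenol | COc1cc(O)cc(OC)c1OC | starting material
2 | 6-hydroxy-2,3,4-trimethoxybenzaldehyde | O=Cc1c(O)cc(OC)c(OC)c1OC | intermediate
3 | 2-methoxybenzene-1,4-diol (methoxyhydroquinone) | COc1cc(O)ccc1O | starting material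
4 | 1,4-bis(benzyloxy)-2-methoxybenzene | COc1cc(OCc2ccccc2)ccc1OCc1ccccc1 | intermediate
5 | N-[2,5-bis(benzyloxy)-4-methoxybenzylidene]-N-methylmethanaminium chloride | COc1cc(OCc2ccccc2)c(C=[N+](C)C)cc1OCc1ccccc1.[Cl-] | intermediate
6 | 2,5-bis(benzyloxy)-4-methoxybenzaldehyde | COc1cc(OCc2ccccc2)c(C=O)cc1OCc1ccccc1 | intermediate
7 | methyl 2-(dimethoxyphosphoryl)-2-methoxyacetate | COC(C(=O)OC)P(=O)(OC)OC | starting material
8 | methyl (Z)-3-[2,5-bis(benzyloxy)-4-methoxyphenyl]-2-methoxyprop-2-enoate | COC(=O)/C(OC)=C/c1cc(OCc2ccccc2)c(OC)cc1OCc1ccccc1 | intermediate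
9 | (Z)-3-[2,5-bis(benzyloxy)-4-methoxyphenyl]-2-methoxyprop-2-enoic acid | OC(=O)/C(OC)=C/c1cc(OCc2ccccc2)c(OC)cc1OCc1ccccc1 | intermediate
10 | mixed anhydride of acid 9 with pivalic acid | CC(C)(C)C(=O)OC(=O)/C(OC)=C/c1cc(OCc2ccccc2)c(OC)cc1OCc1ccccc1 | intermediate
11 | 2-formyl-3,4,5-trimethoxyphenyl (Z)-3-[2,5-bis(benzyloxy)-4-methoxyphenyl]-2-methoxyprop-2-enoate | O=Cc1c(OC)c(OC)c(OC)cc1OC(=O)/C(OC)=C/c1cc(OCc2ccccc2)c(OC)cc1OCc1ccccc1 | intermediate
12 | cis-fused β-lactone of (2R)-2-aryl-4-hydroxy-3,5,6,7-tetramethoxychromane-3-carboxylic acid (lactone bridge on the face anti to the aryl group; C3 and C4 configurations as drawn, lost in the same step) | COc1cc(OCc2ccccc2)c([C@H]2Oc3cc(OC)c(OC)c(OC)c3[C@@H]3OC(=O)[C@]23OC)cc1OCc1ccccc1 | intermediate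
13 | (R)-2-[2,5-bis(benzyloxy)-4-methoxyphenyl]-3,5,6,7-tetramethoxy-2H-chromene | COc1cc(OCc2ccccc2)c([C@H]2Oc3cc(OC)c(OC)c(OC)c3C=C2OC)cc1OCc1ccccc1 | intermediate
14 | C4 alkylborane from 13 (drawn as RBH2; B at C4 and new H at C3 syn, both anti to the C2 aryl group) | COc1cc(OCc2ccccc2)c([C@H]2Oc3cc(OC)c(OC)c(OC)c3[C@H](B)[C@H]2OC)cc1OCc1ccccc1 | intermediate
15 | (2R,3R,4S)-2-[2,5-bis(benzyloxy)-4-methoxyphenyl]-3,5,6,7-tetramethoxychroman-4-ol (3-OMe cis to aryl, 4-OH trans to aryl) | COc1cc(OCc2ccccc2)c([C@H]2Oc3cc(OC)c(OC)c(OC)c3[C@H](O)[C@H]2OC)cc1OCc1ccccc1 | intermediate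
16 | (2R,3S)-2-[2,5-bis(benzyloxy)-4-methoxyphenyl]-3,5,6,7-tetramethoxychroman-4-one (2,3-cis) | COc1cc(OCc2ccccc2)c([C@H]2Oc3cc(OC)c(OC)c(OC)c3C(=O)[C@H]2OC)cc1OCc1ccccc1 | intermediate
17 | (2R,3R)-2-[2,5-bis(benzyloxy)-4-methoxyphenyl]-3,5,6,7-tetramethoxychroman-4-one (2,3-trans) | COc1cc(OCc2ccccc2)c([C@H]2Oc3cc(OC)c(OC)c(OC)c3C(=O)[C@@H]2OC)cc1OCc1ccccc1 | intermediate
18 | (2R,3R)-2-[2,5-bis(benzyloxy)-4-methoxyphenyl]-5-hydroxy-3,6,7-trimethoxychroman-4-one | COc1cc(OCc2ccccc2)c([C@H]2Oc3cc(OC)c(OC)c(O)c3C(=O)[C@@H]2OC)cc1OCc1ccccc1 | intermediate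
19 | (2R,3R)-2-(2,5-dihydroxy-4-methoxyphenyl)-5-hydroxy-3,6,7-trimethoxychroman-4-one | COc1cc(O)c([C@H]2Oc3cc(OC)c(OC)c(O)c3C(=O)[C@@H]2OC)cc1O | target

**Step count:** 10 steps in total. The longest linear sequence is 9 steps (3 to 19, steps 2 to 10).

**Steps most likely to fail**

1. Step 6 (proposed new method). The aryloxide may only be O-acylated without re-ionisation of the ester, or conjugate addition to the electron-rich, α-methoxy-substituted acylammonium ion may be too slow or poorly face-selective. Fallback with known chemistry and a different ring closure, setting out from 6 and 1: an oxazolidinone-auxiliary boron syn-aldol addition of (R)-4-benzyl-3-(2-methoxyacetyl)oxazolidin-2-one to aldehyde 6 (Bu2BOTf, i-Pr2NEt, CH2Cl2, −78 °C) would give (R)-4-benzyl-3-[(2R,3S)-3-(2,5-bis(benzyloxy)-4-methoxyphenyl)-3-hydroxy-2-methoxypropanoyl]oxazolidin-2-one F1. Mitsunobu etherification with phenol 1 (PPh3, DIAD, THF, 0 °C) would invert the benzylic carbinol and give (R)-4-benzyl-3-[(2R,3R)-3-(2,5-bis(benzyloxy)-4-methoxyphenyl)-2-methoxy-3-(3,4,5-trimethoxyphenoxy)propanoyl]oxazolidin-2-one F2. LiOH/H2O2 would release (2R,3R)-3-[2,5-bis(benzyloxy)-4-methoxyphenyl]-2-methoxy-3-(3,4,5-trimethoxyphenoxy)propanoic acid F3. Intramolecular Friedel–Crafts acylation (TFAA, CH2Cl2, 0 °C) at either of the two equivalent positions ortho to the ether oxygen would close ring C and give 17, where the route is rejoined before step 9.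

2. Step 7. The β-methoxy organoborane may undergo β-elimination (loss of the C3 methoxy group), or boron may be delivered to C3. Fallback, setting out from 13: epoxidation with dimethyldioxirane (acetone/CH2Cl2, −40 °C) on the face anti to the aryl group would give the epoxy ether (2R)-2-[2,5-bis(benzyloxy)-4-methoxyphenyl]-3,4-epoxy-3,5,6,7-tetramethoxychromane F4. Reductive opening at the acetal carbon with i-Bu2AlH (CH2Cl2, −78 °C), with hydride delivered from the aluminium bound to the epoxide oxygen as in openings of glycal epoxides, would give 15, where the route is rejoined.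

3. Step 9. Ether cleavage may be unselective, with benzyl ethers lost alongside the wanted demethylation, giving mixtures. Fallback, setting out from 17: a single global Lewis-acid deprotection (excess BCl3 with pentamethylbenzene as benzyl-cation scavenger, CH2Cl2, −78 to 0 °C) would cleave both benzyl ethers and the chelated 5-O-methyl ether and give 19 directly, replacing steps 9 and 10; this fallback makes no new compound (F0).

**Further compounds**
F1 | step 6 | (R)-4-benzyl-3-[(2R,3S)-3-(2,5-bis(benzyloxy)-4-methoxyphenyl)-3-hydroxy-2-methoxypropanoyl]oxazolidin-2-one | COc1cc(OCc2ccccc2)c([C@H](O)[C@@H](OC)C(=O)N2[C@H](Cc3ccccc3)COC2=O)cc1OCc1ccccc1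
F2 | step 6 | (R)-4-benzyl-3-[(2R,3R)-3-(2,5-bis(benzyloxy)-4-methoxyphenyl)-2-methoxy-3-(3,4,5-trimethoxyphenoxy)propanoyl]oxazolidin-2-one | COc1cc(OCc2ccccc2)c([C@@H](Oc2cc(OC)c(OC)c(OC)c2)[C@@H](OC)C(=O)N2[C@H](Cc3ccccc3)COC2=O)cc1OCc1ccccc1
F3 | step 6 | (2R,3R)-3-[2,5-bis(benzyloxy)-4-methoxyphenyl]-2-methoxy-3-(3,4,5-trimethoxyphenoxy)propanoic acid | COc1cc(OCc2ccccc2)c([C@@H](Oc2cc(OC)c(OC)c(OC)c2)[C@@H](OC)C(O)=O)cc1OCc1ccccc1
F4 | step 7 | (2R)-2-[2,5-bis(benzyloxy)-4-methoxyphenyl]-3,4-epoxy-3,5,6,7-tetramethoxychromane (epoxide anti to the aryl group) | COc1cc(OCc2ccccc2)c([C@H]2Oc3cc(OC)c(OC)c(OC)c3[C@@H]3O[C@]23OC)cc1OCc1ccccc1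
F0 | step 9 | none | none
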